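## Analysis of the target

Perrottetin F (15) is an open-chain bis(bibenzyl): four benzene rings, A to D, are joined by two CH2CH2 bridges (A–B and C–D) and by one diaryl ether oxygen between C4 of ring B and C1 of ring C. There is no stereocenter and no ring other than the four arenes, so the whole problem is one of substitution pattern. Rings A and D are identical 3-hydroxyphenyl groups, ring B is a plain para-disubstituted benzene, and ring C is the demanding ring, with aryloxy at C1, hydroxyls at C2 and C3, and the bridge at C5. The C2/C3 catechol is the sensitive group, since it is oxidised by air to an ortho-quinone once deprotonated, and four free phenols rule out harsh basic or oxidising conditions at the end. The difficulty is that the outer oxygens of ring C (C1 and C3) are equivalent in a symmetric pyrogallol-type precursor but must end up different, so a classical route needs a scarce, pre-differentiated trioxygenated building block or extra protecting-group steps. The strategy rests on one feature: without its C3 hydroxyl, ring C is a 2-aryloxy-4-alkylphenol in which C3–H is the only C–H bond ortho to the C2 oxygen, because C1 is blocked by the aryloxy group. The third oxygen can therefore be added last, directed from the C2 oxygen, onto a skeleton built from a cheap 3,4-dioxygenated benzaldehyde whose two oxygens are already differentiated. The phenol before oxygenation is the dimethyl ether of the C3-deoxy natural congener perrottetin E, so the route follows the presumed last biosynthetic oxidation.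

## Retrosynthetic reasoning

15 to 14. The two O–CH3 bonds on rings A and D are cut last. Methyl ethers are the one phenol protection that survives base, ylide, hydrogenation, electrophilic bromine and a hot oxidant. They also guarantee that ring C carries the only free hydroxyl in the molecule, so only one directing group can be installed. The forward step must cleave two aryl methyl ethers without touching the diaryl ether.

14 to 13. The two Si–O bonds of the five-membered silicon bridge on the catechol are cut. The bridge is what the key step leaves behind, and it protects the catechol for as long as it stays. The forward step is a fluoride-induced desilylation under non-basic conditions.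

13 to 11 (through 12). The C3–O bond of ring C is cut, together with the O–Si bond that closes the dioxasilole. This is the one bond that separates ring C from an ordinary 2-aryloxy-4-alkylphenol. Cutting it turns a 1,2,3-trioxygenated ring with unlike outer oxygens into a 3,4-dioxygenated one, for which a differentiated building block (2) exists. The forward reaction must oxygenate one aromatic C–H bond out of fifteen. The silanol tethered to the C2 oxygen of 11 does this, because it can reach only C3.

11 to 9 to 7 and 8. The Si–OH bond and then the aryl O–Si bond are cut. The directing group is put on in two simple operations: silylation of the only free phenol with chlorosilane 8, then conversion of Si–H into Si–OH through bromosilane 10. Nothing else in 7 can be silylated.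

7 to 6. This is a functional-group change only: the four bridge C–H bonds and the phenol O–H are traced back to two alkenes and a benzyl ether. One hydrogenation should saturate both stilbenes and release the ring C phenol, so the benzyl group costs no separate step.

6 to 3 and two molecules of 4 (through ylide 5). Both alkene C=C bonds are cut, each between a bridge carbon on the ring A or D side and the carbon on ring B or C. Rings A and D are identical, so one ylide serves twice in one flask. The cut is placed here because it leaves two aldehydes on the core, and one of them is needed anyway to activate ring B for the ether formation.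

3 to 1 and 2. The diaryl ether C–O bond on the ring B side is cut. Ring B is the electrophile because the para-formyl group of 1 activates fluoride for substitution. The nucleophile is the free 3-hydroxyl of 2, and the 4-oxygen of 2, the future C2 hydroxyl of ring C, is already masked as its benzyl ether. The differentiation of the two ring C oxygens is bought with the starting material.

## Alternatives that were turned down

Alternative 1: The cut is at the two aryl–vinyl bonds between rings A and D and their bridges. Two molecules of 2-methoxybenzoic acid A1 would be joined to the two vinyl groups of the divinyl diaryl ether A2, which carries ring C as its dimethyl ether. The reaction is carboxylate-directed ortho C–H olefination with the rhodium catalyst [Cp*RhCl2]2 A3 and the oxidant Cu(OAc)2 A4, giving the bis(E-stilbene-2-carboxylic acid) A5. Protodecarboxylation, hydrogenation and cleavage of four methyl ethers would follow.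
- For: the carboxyl group of A1 sits between the methoxy group and the new alkene and is then removed, so the meta pattern of rings A and D comes from a very cheap acid. The coupling produces no phosphine oxide, and the reaction type is known for benzoic acids and styrenes.
- Against: the C–H chemistry is spent on two bonds that a Wittig reaction of 4 makes without difficulty. Ring C with its three different oxygens has to be in place in A2 from the start. The ortho-alkenyl acids in A5 can lactonise onto the alkene under the oxidative conditions. Both sites must react, the catalyst A3 is a precious-metal complex, and the oxidant A4 is consumed in stoichiometric amount. Four operations remain after the key step.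
- Comparison: from a purchasable 3,4,5-trioxygenated benzaldehyde this route would be about two steps shorter than the chosen one and has better atom economy. The chosen route offers a cheap 3,4-dioxygenated start (2), only two methyl ethers to cleave, and a single C–H functionalisation on the one bond that makes ring C special.

Alternative 2: The cut runs through rings A and D themselves, two C–C bonds in each. The bis(nitroalkene) A6, with a 4-nitrobut-3-enyl arm on ring B and on ring C, would react twice with 1-methoxy-3-(trimethylsilyloxy)buta-1,3-diene A7 in a (4+2) cycloaddition. Acid-promoted loss of the methoxy group and base-promoted loss of the nitro group would aromatise each new ring, giving A8, which is 15 with the ring C hydroxyls as methyl ethers.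
- For: rings A and D appear directly as free meta-substituted phenols, so they need no protecting group, and no metal is used. The polarity of the diene A7 and of the nitroalkene units of A6 fixes the meta relationship.
- Against: two simple aryl rings that can be bought in 4 are built from scratch. A6 needs each arm of a core dialdehyde lengthened by two carbons and then a nitroaldol condensation. Alkyl-substituted nitroalkenes are modest dienophiles and shift their double bond out of conjugation under base. Two cycloadditions and two aromatisations must all succeed. Ring C again has to be trioxygenated from the start, and its two methyl ethers still have to be cleaved.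
- Comparison: this alternative is stronger on protecting-group count for rings A and D. The chosen route is shorter to the key intermediate and every step before the key step is routine.

Alternative 3: The cut runs through ring B. The acyl pyrone A9, 5-[(3-methoxyphenyl)acetyl]-2-pyrone, and the ethynyl ether A10 of the ring C phenol, which carries the ring D arm and two methyl ethers, would undergo (4+2) cycloaddition and decarboxylative cycloreversion. The nucleophilic terminal alkyne carbon bonds to C6 of the pyrone and the oxygen-bearing carbon to C3, which places the acyl group and the aryloxy group para and gives the deoxybenzoin A11.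
- For: the route is convergent. Ring B and the diaryl ether linkage arise in one pericyclic step with polarity-controlled regiochemistry, and no activated aryl halide is needed.
- Against: ring B is the simplest ring of the target and is available intact in 1. Aryl ethynyl ethers such as A10 are labile and take several steps to make. A9 has an acidic methylene next to an electrophilic pyrone. The ketone of A11 must be removed afterwards, and four methyl ethers must then be cleaved. The ring C fragment again needs the full trioxygenation pattern.
- Comparison: this alternative is stronger on convergence. The chosen route is linear but short, uses one commercial piece for each ring, and has a single step of real uncertainty.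

Key step: step 6

Assumption: compound 6 is expected as a mixture of alkene isomers and is hydrogenated as such, so its SMILES carries no double-bond descriptors.

## Route

Step 1
Reactants: 1 4-fluorobenzaldehyde; 2 4-benzyloxy-3-hydroxybenzaldehyde
Product: 3 4-(benzyloxy)-3-(4-formylphenoxy)benzaldehyde
Conditions: K2CO3, DMF, 120 °C
Reagents that add atoms: none
Why: Nucleophilic aromatic substitution: the phenoxide of 2 displaces fluoride from 1, which is activated by the para-formyl group; neither aldehyde is enolisable and the benzyl ether is inert to carbonate.

Step 2
Reactants: 3 4-(benzyloxy)-3-(4-formylphenoxy)benzaldehyde; 4 (3-methoxybenzyl)triphenylphosphonium chloride (2.4 equiv)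
Product: 6 1-(benzyloxy)-4-[2-(3-methoxyphenyl)ethenyl]-2-{4-[2-(3-methoxyphenyl)ethenyl]phenoxy}benzene (E/Z mixture at both alkenes), via ylide (3-methoxybenzylidene)triphenylphosphorane 5 (not isolated)
Conditions: KOtBu, THF, 0 °C to rt
Reagents that add atoms: none
Why: Double Wittig reaction of a semi-stabilised benzylic ylide with two aromatic aldehydes; the two formyl groups react in succession and the alkene geometry does not matter because both double bonds are saturated in the next step.

Step 3
Reactants: 6 1-(benzyloxy)-4-[2-(3-methoxyphenyl)ethenyl]-2-{4-[2-(3-methoxyphenyl)ethenyl]phenoxy}benzene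
Product: 7 4-[2-(3-methoxyphenyl)ethyl]-2-{4-[2-(3-methoxyphenyl)ethyl]phenoxy}phenol
Conditions: H2 (1 atm), 10% Pd/C, EtOAc–EtOH, rt
Reagents that add atoms: none
Why: Heterogeneous catalytic hydrogenation should saturate both stilbene double bonds and hydrogenolyse the benzyl ether in the same operation; the diaryl ether and the methyl ethers are inert under these conditions.

Step 4
Reactants: 7 4-[2-(3-methoxyphenyl)ethyl]-2-{4-[2-(3-methoxyphenyl)ethyl]phenoxy}phenol; 8 di-tert-butylchlorosilane
Product: 9 di-tert-butyl(4-[2-(3-methoxyphenyl)ethyl]-2-{4-[2-(3-methoxyphenyl)ethyl]phenoxy}phenoxy)silane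
Conditions: imidazole, DMF, rt to 50 °C
Reagents that add atoms: none
Why: Silylation of the only free phenol by substitution at silicon with imidazole as base and nucleophilic catalyst; the Si–H chlorosilane is the least hindered di-tert-butylsilyl electrophile and should tolerate the ortho aryloxy group.

Step 5
Reactants: 9 di-tert-butyl(4-[2-(3-methoxyphenyl)ethyl]-2-{4-[2-(3-methoxyphenyl)ethyl]phenoxy}phenoxy)silane
Product: 11 di-tert-butyl(4-[2-(3-methoxyphenyl)ethyl]-2-{4-[2-(3-methoxyphenyl)ethyl]phenoxy}phenoxy)silanol, via bromosilane 10 (not isolated)
Conditions: NBS, CH2Cl2, 0 °C; then H2O, Et3N, THF, 0 °C to rt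
Reagents that add atoms: water, O (the silanol oxygen); N-bromosuccinimide, O=C1CCC(=O)N1Br (its bromine is held only in intermediate 10)
Why: The Si–H bond is brominated by NBS at 0 °C far faster than an anisole ring, and the silyl bromide hydrolyses on addition of water and amine; the two tert-butyl groups prevent condensation to a disiloxane and shield the aryl O–Si bond.

Step 6
Reactants: 11 di-tert-butyl(4-[2-(3-methoxyphenyl)ethyl]-2-{4-[2-(3-methoxyphenyl)ethyl]phenoxy}phenoxy)silanol
Product: 13 2,2-di-tert-butyl-6-[2-(3-methoxyphenyl)ethyl]-4-{4-[2-(3-methoxyphenyl)ethyl]phenoxy}-1,3,2-benzodioxasilole (ring C catechol bridged by di-tert-butylsilylene), via C3-acetoxy silanol 12 (not isolated)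
Conditions: Pd(OPiv)2 (5 mol%), PhI(OAc)2 (2 equiv), PhMe, 100 °C
Reagents that add atoms: (diacetoxyiodo)benzene, CC(=O)OI(OC(C)=O)c1ccccc1 (supplies the C3 oxygen; its acetyl group is held only in intermediate 12)
Why: Silanol-directed, palladium-catalysed C–H oxygenation of phenols to catechols is a known reaction type, applied here to a 2-aryloxy-4-alkylphenol. The silanol oxygen of 11 binds divalent palladium and delivers it to C3 of ring C through a six-membered palladacycle (Pd, O, Si, O, C2, C3). PhI(OAc)2 oxidises the palladacycle to a tetravalent palladium acetate, and C–O reductive elimination gives the aryl acetate 12. Under the acidic conditions the acetyl group passes to the silanol oxygen and the freed C3 oxygen attacks silicon with loss of acetic acid, so the five-membered 1,3,2-dioxasilole closes by O–Si bond formation, an exo substitution at silicon. No stereocenter is formed. The step needs site selectivity among fifteen aromatic and eight benzylic C–H bonds; it is secured because C1, the other position ortho to the C2 oxygen, carries the aryloxy group and every other C–H bond lies outside the reach of a six-membered palladacycle. Rings A and D carry methyl ethers and so offer no second directing group, and delivery of the oxygen at carbon by the metal avoids oxidants that pass through ortho-quinones and could attack the aryloxy-bearing C1.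

Step 7
Reactants: 13 2,2-di-tert-butyl-6-[2-(3-methoxyphenyl)ethyl]-4-{4-[2-(3-methoxyphenyl)ethyl]phenoxy}-1,3,2-benzodioxasilole
Product: 14 5-[2-(3-methoxyphenyl)ethyl]-3-{4-[2-(3-methoxyphenyl)ethyl]phenoxy}benzene-1,2-diol
Conditions: Bu4NF, AcOH, THF, 0 °C to rt, under argon
Reagents that add atoms: none
Why: Fluoride-induced desilylation: the strong Si–F bond drives cleavage of both aryl O–Si bonds of the strained five-membered ring, and the acetic acid buffer keeps the catechol protonated so that it is not oxidised by air.

Step 8
Reactants: 14 5-[2-(3-methoxyphenyl)ethyl]-3-{4-[2-(3-methoxyphenyl)ethyl]phenoxy}benzene-1,2-diol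
Product: 15 perrottetin F, 5-[2-(3-hydroxyphenyl)ethyl]-3-{4-[2-(3-hydroxyphenyl)ethyl]phenoxy}benzene-1,2-diol
Conditions: BBr3 (excess), CH2Cl2, −78 °C to rt; then H2O
Reagents that add atoms: none
Why: Lewis-acid cleavage of aryl methyl ethers: boron binds the ether oxygen and bromide attacks the methyl carbon; the diaryl ether has no sp3 carbon for bromide to attack and should survive, and the aryl borates are hydrolysed in the work-up.

## Compound list

1 | 4-fluorobenzaldehyde | O=Cc1ccc(F)cc1 | starting material
2 | 4-benzyloxy-3-hydroxybenzaldehyde | O=Cc1ccc(OCc2ccccc2)c(O)c1 | starting material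
3 | 4-(benzyloxy)-3-(4-formylphenoxy)benzaldehyde | O=Cc1ccc(Oc2cc(C=O)ccc2OCc2ccccc2)cc1 | intermediate
4 | (3-methoxybenzyl)triphenylphosphonium chloride | COc1cccc(C[P+](c2ccccc2)(c2ccccc2)c2ccccc2)c1.[Cl-] | starting material
5 | (3-methoxybenzylidene)triphenylphosphorane (ylide, not isolated) | COc1cccc(C=P(c2ccccc2)(c2ccccc2)c2ccccc2)c1 | intermediate
6 | 1-(benzyloxy)-4-[2-(3-methoxyphenyl)ethenyl]-2-{4-[2-(3-methoxyphenyl)ethenyl]phenoxy}benzene, E/Z mixture at both alkenes (geometry not defined) | COc1cccc(C=Cc2ccc(Oc3cc(C=Cc4cccc(OC)c4)ccc3OCc3ccccc3)cc2)c1 | intermediate
7 | 4-[2-(3-methoxyphenyl)ethyl]-2-{4-[2-(3-methoxyphenyl)ethyl]phenoxy}phenol | COc1cccc(CCc2ccc(Oc3cc(CCc4cccc(OC)c4)ccc3O)cc2)c1 | intermediate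
8 | di-tert-butylchlorosilane | CC(C)(C)[SiH](Cl)C(C)(C)C | starting material
9 | di-tert-butyl(aryloxy)silane of phenol 7 (Si–H) | COc1cccc(CCc2ccc(Oc3cc(CCc4cccc(OC)c4)ccc3O[SiH](C(C)(C)C)C(C)(C)C)cc2)c1 | intermediate
10 | bromo(di-tert-butyl)(aryloxy)silane of phenol 7 (not isolated) | COc1cccc(CCc2ccc(Oc3cc(CCc4cccc(OC)c4)ccc3O[Si](Br)(C(C)(C)C)C(C)(C)C)cc2)c1 | intermediate
11 | di-tert-butyl(aryloxy)silanol of phenol 7 (precursor of the key step) | COc1cccc(CCc2ccc(Oc3cc(CCc4cccc(OC)c4)ccc3O[Si](O)(C(C)(C)C)C(C)(C)C)cc2)c1 | intermediate
12 | 2-{[di-tert-butyl(hydroxy)silyl]oxy}-5-[2-(3-methoxyphenyl)ethyl]-3-{4-[2-(3-methoxyphenyl)ethyl]phenoxy}phenyl acetate (not isolated) | COc1cccc(CCc2ccc(Oc3cc(CCc4cccc(OC)c4)cc(OC(C)=O)c3O[Si](O)(C(C)(C)C)C(C)(C)C)cc2)c1 | intermediate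
13 | 2,2-di-tert-butyl-6-[2-(3-methoxyphenyl)ethyl]-4-{4-[2-(3-methoxyphenyl)ethyl]phenoxy}-1,3,2-benzodioxasilole (product of the key step) | COc1cccc(CCc2ccc(Oc3cc(CCc4cccc(OC)c4)cc4O[Si](C(C)(C)C)(C(C)(C)C)Oc34)cc2)c1 | intermediate
14 | 5-[2-(3-methoxyphenyl)ethyl]-3-{4-[2-(3-methoxyphenyl)ethyl]phenoxy}benzene-1,2-diol | COc1cccc(CCc2ccc(Oc3cc(CCc4cccc(OC)c4)cc(O)c3O)cc2)c1 | intermediate
15 | perrottetin F | Oc1cccc(CCc2ccc(Oc3cc(CCc4cccc(O)c4)cc(O)c3O)cc2)c1 | target

## Step count and risk

Total step count: 8. Longest linear sequence: 8 steps (1 and 2 to 15); compounds 4 and 8 are bought and enter directly.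

Step 6 (key step). The most likely failure is slow cyclopalladation at C3, because the aryloxy group at C1 crowds the silanol. Undirected oxidation of the electron-rich rings or of the benzylic positions, or loss of the silyl group in the hot acidic medium, could then overtake the directed pathway. The fallback builds the C3 oxygen by way of a carbon substituent and sets out from phenol 7. Magnesium-mediated ortho-formylation (MgCl2, Et3N, paraformaldehyde, MeCN, reflux) can only go to C3 and should give 2-hydroxy-5-[2-(3-methoxyphenyl)ethyl]-3-{4-[2-(3-methoxyphenyl)ethyl]phenoxy}benzaldehyde F1. Dakin oxidation (H2O2, NaOH, THF–H2O, 0 °C, degassed) then converts the formyl group, through the aryl formate F2 that hydrolyses in the flask, into the hydroxyl. The route is rejoined at catechol 14 and steps 4 to 7 are bypassed.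

Step 5. The most likely failure is electrophilic bromination of an anisole ring or of ring C, or radical bromination at a benzylic position, in competition with bromination of the Si–H bond. The fallback sets out from silane 9 and uses metal-catalysed dehydrogenative hydrolysis ([RuCl2(p-cymene)]2, H2O, MeCN, rt to 60 °C). This turns Si–H into Si–OH with release of dihydrogen and involves no electrophilic halogen. It comes back at silanol 11 and makes no new compound.

Step 4. The most likely failure is incomplete silylation, since the phenol oxygen is flanked by the aryloxy group and the chlorosilane carries two tert-butyl groups, or partial loss of the silyl ether during purification. The fallback sets out from phenol 7 and uses the far more electrophilic tBu2Si(OTf)2 with 2,6-lutidine in CH2Cl2 at 0 °C. The resulting di-tert-butyl(aryloxy)silyl triflate F3 is hydrolysed in the aqueous NaHCO3 work-up to silanol 11, so the Si–H stage (steps 4 and 5) is skipped.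

Step 8. The most likely failure is incomplete cleavage that stops at a monomethyl ether, because the Lewis acid is first tied up by the catechol oxygens, or oxidative degradation of the catechol during work-up. The fallback sets out from 14 and changes the mechanism from Lewis-acid activation to nucleophilic dealkylation: NaSEt in DMF at 130 °C under argon attacks the methyl carbons directly, followed by acidic work-up. It comes back at 15 and makes no new compound.

## Further compounds

F1 | step 6 | 2-hydroxy-5-[2-(3-methoxyphenyl)ethyl]-3-{4-[2-(3-methoxyphenyl)ethyl]phenoxy}benzaldehyde | COc1cccc(CCc2ccc(Oc3cc(CCc4cccc(OC)c4)cc(C=O)c3O)cc2)c1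
F2 | step 6 | 2-hydroxy-5-[2-(3-methoxyphenyl)ethyl]-3-{4-[2-(3-methoxyphenyl)ethyl]phenoxy}phenyl formate | COc1cccc(CCc2ccc(Oc3cc(CCc4cccc(OC)c4)cc(OC=O)c3O)cc2)c1
F0 | step 5 | none | none
F3 | step 4 | di-tert-butyl(4-[2-(3-methoxyphenyl)ethyl]-2-{4-[2-(3-methoxyphenyl)ethyl]phenoxy}phenoxy)silyl trifluoromethanesulfonate | COc1cccc(CCc2ccc(Oc3cc(CCc4cccc(OC)c4)ccc3O[Si](OS(=O)(=O)C(F)(F)F)(C(C)(C)C)C(C)(C)C)cc2)c1
F0 | step 8 | none | none
A1 | alternative 1 | 2-methoxybenzoic acid | COc1ccccc1C(=O)O
A2 | alternative 1 | 5-ethenyl-1-(4-ethenylphenoxy)-2,3-dimethoxybenzene | C=Cc1ccc(Oc2cc(C=C)cc(OC)c2OC)cc1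
A3 | alternative 1 | pentamethylcyclopentadienylrhodium dichloride dimer, [Cp*RhCl2]2 | C[C-]1C(C)=C(C)C(C)=C1C.C[C-]1C(C)=C(C)C(C)=C1C.[Cl-].[Cl-].[Cl-].[Cl-].[Rh+3].[Rh+3]
A4 | alternative 1 | copper diacetate, Cu(OAc)2 | CC(=O)[O-].CC(=O)[O-].[Cu+2]
A5 | alternative 1 | bis(E-stilbene-2-carboxylic acid), carboxyl between methoxy and alkene on rings A and D, ring C as dimethyl ether | COc1cccc(/C=C/c2ccc(Oc3cc(/C=C/c4cccc(OC)c4C(=O)O)cc(OC)c3OC)cc2)c1C(=O)O
A6 | alternative 2 | 1,2-dimethoxy-5-[(E)-4-nitrobut-3-enyl]-3-{4-[(E)-4-nitrobut-3-enyl]phenoxy}benzene | COc1cc(CC/C=C/[N+](=O)[O-])cc(Oc2ccc(CC/C=C/[N+](=O)[O-])cc2)c1OC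
A7 | alternative 2 | (E)-1-methoxy-3-(trimethylsilyloxy)buta-1,3-diene | CO/C=C/C(=C)O[Si](C)(C)C
A8 | alternative 2 | perrottetin F with the two ring C hydroxyls as methyl ethers | Oc1cccc(CCc2ccc(Oc3cc(CCc4cccc(O)c4)cc(OC)c3OC)cc2)c1
A9 | alternative 3 | 5-[(3-methoxyphenyl)acetyl]-2H-pyran-2-one | COc1cccc(CC(=O)c2ccc(=O)oc2)c1
A10 | alternative 3 | 1-(ethynyloxy)-2,3-dimethoxy-5-[2-(3-methoxyphenyl)ethyl]benzene | C#COc1cc(CCc2cccc(OC)c2)cc(OC)c1OC
A11 | alternative 3 | deoxybenzoin with all four rings, ketone at the ring B end of the A–B bridge | COc1cccc(CC(=O)c2ccc(Oc3cc(CCc4cccc(OC)c4)cc(OC)c3OC)cc2)c1
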